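Ring atoms are numbered as in tetracyclo[6.4.0.0^2,7.0^3,6]dodecane: ring A = C1, C8–C12; ring B = C1, C2, C7, C8; ring C = C2, C3, C6, C7; ring D = C3–C6; the chain sits on C10.

## Analysis of the target

The target 30 is a 2-O-alkylglycerol: a propane-1,3-diol whose C2 oxygen carries an unbranched eight-carbon chain ending on C10 of a cyclohexane (ring A) fused in a line to three cyclobutanes (rings B, C, D). All seven stereocenters lie in the ring system (C1, C2, C3, C6, C7, C8, C10); the glycerol C2 has two identical CH2OH arms and is not a stereocenter. The three ring fusions are cis and consecutive rings are anti (A anti to C across B, B anti to D across C), so the ladder is a staircase, and the chain on C10 lies on the face of ring A that also carries ring B (H-1, H-8 and H-10 cis). Without the chain the hydrocarbon is meso, so the absolute configuration is only the choice of which of two enantiotopic ring A positions carries the chain, and C10 is too remote from C1 and C8 to steer their formation. The dialkyl ether and the 1,3-diol are robust; the sensitivity is strain, since the two bicyclo[2.2.0]hexane units (B/C and C/D) cleave thermally well below 200 °C and are vulnerable to radicals on a carbon attached to a four-membered ring, to strong Lewis acids and to hydrogenolysis catalysts. The difficulty is to build three contiguous cyclobutanes with six contiguous cis,anti stereocenters, in the right sense to C10, under mild conditions. The route rests on ring D: it is the only cyclobutane with two CH2 groups (C4, C5), so one of them can begin as a ketone carbonyl, which makes ring D the [2+2] adduct of a ketene across a C3=C6 cyclobutene; once ring D is removed, the same holds for ring C and then for ring B.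

## Retrosynthetic reasoning

**Head group.** 30 is opened at the acetal to 29, and 29 is cut at the bond between chain C1 and the glycerol oxygen into mesylate 26 and alkoxide 28, made from the symmetric alcohol 27. Cutting on the chain side puts the SN2 reaction on a primary carbon and makes the achiral secondary glycerol carbon the nucleophile; the reverse polarity would need substitution at a secondary carbon. The forward step has to outrun E2 elimination of 26.

**Chain terminus.** 26 comes from alcohol 25 and 25 from its silyl ether 24. A silyl group is chosen because it survives Lewis acid, dissolving metal, organolithium and alkoxide, and leaves under neutral, non-reductive conditions; a hydrogenolytic deprotection would put the strained σ-bonds at risk.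

**Carbonyl and chlorines of ring D.** 24 is the deoxygenation product of cyclobutanone 22 (through hydrazone 23), and 22 the dechlorination product of 21. These are pure functional-group removals at C4/C5, the only ring carbons of the ladder that carry two hydrogens. The deoxygenation must run near room temperature and by an anionic, not a radical, pathway.

**Ring D.** 21 is cut at C3–C4 and C5–C6 into cyclobutene 20 and dichloroketene 9, generated from 8. This is the only cyclobutane that can be removed as a two-carbon unit without leaving a substituent behind. The cut gains two C–C bonds, one ring and two stereocenters in one thermal operation. Whichever way round 9 adds, the same hydrocarbon results later. The forward reaction has to take the face of the cyclobutene anti to ring B.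

**Ring C.** The cyclobutene of 20 is the Shapiro product of tosylhydrazone 18 (through vinyllithium 19), made from ketone 17 and 12. 17 comes from 16, and 16 is cut exactly as ring D into cyclobutene 15 and 9. The ketone-to-alkene conversion places the π-bond where the next ketene must add and erases the regiochemistry of the previous addition.

**Ring B and the facial problem.** 15 comes the same way from 13 (through 14), 11, 10, and finally from cyclohexene 7 and 9. Here nothing in the substrate decides the face: the stereocenter of 7 is remote from the alkene. Both faces must therefore be expected to react, so 10, 11 and 13 are carried as pairs of facial diastereomers and only the material that becomes 15 is used. The separation is placed after the Shapiro step because only there have the regioisomers merged, so that two compounds are left instead of four.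

**Chain.** 7 is cut between chain C1 and C2 into tosylate 3 and Grignard reagent 6. 3 comes from alcohol 2 and the commercial acid 1, which supplies C10 with its absolute configuration; 6 comes from 5 and 4. The coupling is one carbon away from the stereocenter and cannot disturb it.

## Alternatives that were turned down

**Alternative 1: electrocyclic cascade.** The chain-free meso diene A3 (ring A cyclohexene, ring D cyclobutene) is cut at C3–C6 and then at C2–C7, leading back to the cis-fused bicyclic tetraene A1.
- Forward: heating equilibrates A1 with its valence isomer A2 by disrotatory 6π closure (ring B), and irradiation closes the cyclohexadiene ring of A2 by disrotatory 4π closure (rings C and D) to A3.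
- For: the whole ladder forms from a simple bicycle with no redox adjustment and no regioisomers, and the ring A alkene is a handle for the chain. On step count to the carbon skeleton it is clearly stronger than the twelve steps needed here to reach 20.
- Against: the photochemical closure of a conjugated cyclohexadiene competes with its ring opening to a triene, usually the main photoreaction, so the drain of the equilibrium is inefficient. The 6π closure can place ring A syn or anti to the new ring. A3 is meso, so both C10 and the absolute configuration must be created late by an enantioselective desymmetrisation of the ring A alkene, beside a more reactive cyclobutene that must then be saturated without hydrogenolysis.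
- Comparison: the chosen route carries the absolute configuration from step 1 and closes each ring thermally with a predictable exo preference. It pays with length and with one unselective cycloaddition.

**Alternative 2: photochemical zipper.** All four rungs (C1–C8, C2–C7, C3–C6, C4–C5) are cut at once, taking acetonide A5 (identical with 29) back to the acyclic (E,E)-tetraene A4, two terminal dienes joined by a four-carbon tether that bears the chain.
- Forward: sensitised irradiation stacks the dienes; a first [2+2] closes rings A and B and a second closes rings C and D.
- For: it is by far the most convergent plan, one step from 29 and two from 30. On step economy nothing here competes with it.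
- Against: a flexible four-atom tether does not enforce parallel stacking. Excited dienes also undergo E/Z isomerisation and 1,4-closures to six- and eight-membered rings. The intermediate cis-divinylcyclobutane is set up for a Cope rearrangement, and its isolated vinyl groups no longer accept the excitation. The single stereocenter in the tether would have to control six new ones across the same weak relationship that defeats selectivity in ring B here.
- Comparison: the chosen strategy forms the same bonds as separate, well-understood thermal events and confines the facial problem to one early, inexpensive stage.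

**Alternative 3: carbene ring expansion.** Ring D of ladderene A7 is cut at the bond from one C/D fusion carbon to a ring D CH and contracted to a cyclopropane, giving housane tosylhydrazone A6.
- Forward: base and heat (Bamford–Stevens) give a cyclopropylcarbene, and a 1,2-shift of a cyclopropane bond expands it to the cyclobutene.
- For: it is thermal; the two cyclopropane bonds that can migrate are equivalent; exo cyclopropanation of a cyclobutene like 20 would set C3/C6 as reliably as the ketene; and zinc salts are kept away from the strained alkene. On stereocontrol it equals the chosen route.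
- Against: carbene generation from a tosylhydrazone salt needs heating well above 100 °C, outside the thermal window of the bicyclo[2.2.0]hexane units and of the bicyclo[2.1.0]pentane unit of A6. Cyclopropylcarbenes also fragment to alkene plus alkyne, here assisted by strain. A6 needs cyclopropanation, oxidation-state adjustment and hydrazone formation from a cyclobutene of the type of 20, and A7 still needs a non-hydrogenolytic saturation.
- Comparison: the ketene route makes both ring D bonds in one step at or below 35 °C and needs two further steps to the hydrocarbon.

Key step: step 13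

**Remarks on the chemistry.**
- Each ketene cycloadduct forms as two regioisomers (carbonyl on either former alkene carbon) that converge later; they are carried under one number and one member is drawn.
- The first cycloaddition cannot tell the two faces of 7 apart, so 10, 11 and 13 each also cover both facial diastereomers; 15 and every later number stand for the single diastereomer kept in step 8.
- Dichloroketene 9 cannot be stored. It is made afresh from 8 and zinc in the flask in each of steps 5, 9 and 13 and is consumed as it forms.
- Compounds 1, 4, 8, 12 and 27 are taken as purchasable.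

## Route

Step 1
Reactants: 1 (S)-cyclohex-3-ene-1-carboxylic acid
Product: 2 (S)-cyclohex-3-en-1-ylmethanol
Conditions: LiAlH4, THF, 0 °C → rt
Reagents that add atoms: none
Why: Hydride reduction of a carboxylic acid to the primary alcohol; the carboxylate is not enolised, so the stereocenter is kept, and the ring alkene is inert to LiAlH4.

Step 2
Reactants: 2 (S)-cyclohex-3-en-1-ylmethanol
Product: 3 (S)-cyclohex-3-en-1-ylmethyl 4-methylbenzenesulfonate
Conditions: TsCl, Et3N, DMAP (cat.), CH2Cl2, 0 °C → rt
Reagents that add atoms: p-toluenesulfonyl chloride, Cc1ccc(cc1)S(Cl)(=O)=O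
Why: Sulfonylation of a primary alcohol gives the leaving group for the chain coupling without touching the stereocenter.

Step 3
Reactants: 4 7-bromoheptan-1-ol
Product: 5 (7-bromoheptyloxy)triisopropylsilane
Conditions: TIPSCl, imidazole, DMF, rt
Reagents that add atoms: chlorotriisopropylsilane, CC(C)[Si](Cl)(C(C)C)C(C)C
Why: Silylation of a primary alcohol; the triisopropylsilyl ether tolerates Grignard formation, ZnCl2 with acid chloride, Zn/AcOH, n-BuLi and KOtBu, and is later removed by fluoride, so no hydrogenolysis is needed on the strained product.

Step 4
Reactants: 3 (S)-cyclohex-3-en-1-ylmethyl 4-methylbenzenesulfonate; 5 (7-bromoheptyloxy)triisopropylsilane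
Product: 7 (S)-{[8-(cyclohex-3-en-1-yl)octyl]oxy}triisopropylsilane, via Grignard reagent 6 (not isolated)
Conditions: 5, Mg, THF, 40 °C; then 3, Li2CuCl4 (5 mol %), THF, −20 °C → rt
Reagents that add atoms: none
Why: Copper-catalysed sp3–sp3 coupling of a primary alkyl Grignard reagent with a primary tosylate (Kochi/Fouquet–Schlosser type), which is routine for β-branched tosylates; the stereocenter is one carbon away from the reacting centre and is not involved.

Step 5
Reactants: 7 (S)-{[8-(cyclohex-3-en-1-yl)octyl]oxy}triisopropylsilane; 8 trichloroacetyl chloride
Product: 10 bicyclic dichlorocyclobutanones (two regioisomers of each facial diastereomer; the 4-substituted cis isomer is drawn), via dichloroketene 9 (not isolated)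
Conditions: Zn(Cu), DME, Et2O, 8 added slowly, 25–35 °C
Reagents that add atoms: none
Why: [2+2] cycloaddition of dichloroketene, made in the flask by zinc dechlorination of 8, to an unactivated cis-disubstituted cycloalkene; suprafacial addition fixes the cis A/B fusion. The remote stereocenter should bias neither face nor orientation, so all four isomers are expected and are carried on until the regioisomers converge in step 8.

Step 6
Reactants: 10 bicyclic dichlorocyclobutanones
Product: 11 bicyclic cyclobutanones (same isomer set; 4-substituted cis-fused bicyclo[4.2.0]octan-7-one drawn)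
Conditions: Zn dust, AcOH, rt
Reagents that add atoms: none
Why: Zinc in acetic acid reduces the α,α-dichloroketone through zinc enolates to the parent cyclobutanone; the silyl ether survives and the cis ring fusion, the only unstrained one, cannot epimerise productively.

Step 7
Reactants: 11 bicyclic cyclobutanones; 12 p-toluenesulfonyl hydrazide
Product: 13 tosylhydrazones of 11
Conditions: EtOH, rt
Reagents that add atoms: none
Why: Condensation of an electrophilic cyclobutanone with a sulfonyl hydrazide proceeds without added acid and gives the Shapiro substrate.

Step 8
Reactants: 13 tosylhydrazones of 11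
Product: 15 cis-bicyclic cyclobutene with H-1/H-3/H-6 all cis (single diastereomer), via cyclobutenyllithium 14 (not isolated)
Conditions: n-BuLi (3 equiv), TMEDA, THF, −78 °C → rt; H2O; then AgNO3/SiO2 chromatography
Reagents that add atoms: none
Why: Shapiro reaction: the N–H and then the α-CH2 syn to the sulfonamide are deprotonated, sulfinate and N2 are lost and the cyclobutenyllithium is protonated on quench. The ring-fusion α-CH is not removed, so both regioisomers give the same C7=C8 alkene and only the two facial diastereomers remain; the one with the chain on the cyclobutene face of ring A is kept as 15 and the other is removed in the chromatography.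

Step 9
Reactants: 15 cis-bicyclic cyclobutene; 8 trichloroacetyl chloride
Product: 16 tricyclic dichlorocyclobutanone (two regioisomers; 9-substituted 4,4-dichlorotricyclo[4.4.0.0^2,5]decan-3-one drawn)
Conditions: Zn(Cu), DME, Et2O, 8 added slowly, 20–30 °C
Reagents that add atoms: none
Why: The same ketene [2+2] as in step 5, with dichloroketene 9 made again from 8 and zinc in the flask, now on a strained cyclobutene. The folded cis-bicyclo[4.2.0]octene exposes only the face anti to ring A, which sets the two B/C fusion carbons with the A/C anti relationship, and the regioisomers converge again in step 12.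

Step 10
Reactants: 16 tricyclic dichlorocyclobutanone
Product: 17 tricyclic cyclobutanone (tricyclo[4.4.0.0^2,5]decan-3-one with the chain at C9 or C8)
Conditions: Zn dust, AcOH, rt
Reagents that add atoms: none
Why: Zinc/acetic acid dechlorination as in step 6, kept at room temperature because the product contains a bicyclo[2.2.0]hexanone.

Step 11
Reactants: 17 tricyclic cyclobutanone; 12 p-toluenesulfonyl hydrazide
Product: 18 tosylhydrazone of 17
Conditions: EtOH, rt
Reagents that add atoms: none
Why: Hydrazone condensation as in step 7; the strained carbonyl gains relief on becoming tetrahedral in the addition step and reacts readily.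

Step 12
Reactants: 18 tosylhydrazone of 17
Product: 20 tricyclic cyclobutene (8-substituted tricyclo[4.4.0.0^2,5]dec-3-ene with rings A/C anti), via vinyllithium 19 (not isolated)
Conditions: n-BuLi (3 equiv), TMEDA, THF, −78 °C → rt; H2O
Reagents that add atoms: none
Why: Shapiro reaction as in step 8; only the CH2 α-hydrogens can be removed because the other α-carbon is a bicyclo[2.2.0] bridgehead, and the reaction stays at or below room temperature, where the bicyclo[2.2.0]hex-2-ene unit does not open.

Step 13
Reactants: 20 tricyclic cyclobutene; 8 trichloroacetyl chloride
Product: 21 tetracyclic dichlorocyclobutanone (two regioisomers; 11-substituted 5,5-dichlorotetracyclo[6.4.0.0^2,7.0^3,6]dodecan-4-one drawn)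
Conditions: Zn(Cu), DME, Et2O, 8 added slowly, 20–30 °C
Reagents that add atoms: none
Why: Zinc converts 8 in the flask into dichloroketene 9, whose electrophilic central carbon is attacked by the cyclobutene π-bond of 20 in a concerted, asynchronous, orthogonal [π2s + π2a] cycloaddition. The closest known reaction type is the dichloroketene [2+2] with unactivated cycloalkenes and with strained alkenes such as norbornene and cyclobutenes. Ring D closes by this intermolecular [2+2], which forms C3–C4 and C5–C6 together, and suprafacial addition on the alkene makes the C/D fusion cis. The new stereocenters C3 and C6 are set by approach to the convex face of the folded bicyclo[2.2.0]hex-2-ene unit, anti to ring B, whose two remaining carbons block the concave face. Only facial selectivity is needed: both regioisomers give the same hydrocarbon after steps 14 and 15, and the cyclobutene is the only π-bond in 20. The pyramidalised, strained alkene is a better donor than the cyclohexene of step 5, so the reaction should run at ambient temperature, far below the ring-opening temperature of 20. DME binds the ZnCl2 formed and slow addition keeps the ketene concentration low, which guards against cationic opening of the cyclobutene and against ketene oligomerisation.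

Step 14
Reactants: 21 tetracyclic dichlorocyclobutanone
Product: 22 tetracyclic cyclobutanone (tetracyclo[6.4.0.0^2,7.0^3,6]dodecan-4-one with the chain at C11 or C10)
Conditions: Zn dust, AcOH, rt
Reagents that add atoms: none
Why: Zinc/acetic acid dechlorination as in steps 6 and 10; the two regioisomers now differ only in which ring D carbon carries the carbonyl.

Step 15
Reactants: 22 tetracyclic cyclobutanone
Product: 24 silyl ether of the ladderane alcohol, via hydrazone 23 (not isolated)
Conditions: N2H4·H2O, EtOH, rt → 50 °C; evaporate; KOtBu, DMSO, rt
Reagents that add atoms: none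
Why: Wolff–Kishner reduction in the Cram variant: the preformed hydrazone is deprotonated by KOtBu in DMSO and loses N2 at room temperature, so the ladder never meets the temperatures of the classical procedure at which bicyclo[2.2.0]hexanes cleave. The pathway is carbanionic, which avoids a radical next to the four-membered rings, and both regioisomeric ketones give the same hydrocarbon.

Step 16
Reactants: 24 silyl ether of the ladderane alcohol
Product: 25 8-(all-cis,anti,anti-tetracyclo[6.4.0.0^2,7.0^3,6]dodecan-10-yl)octan-1-ol
Conditions: TBAF, THF, rt
Reagents that add atoms: none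
Why: Fluoride cleaves the Si–O bond under neutral, non-reductive conditions that leave the strained hydrocarbon untouched.

Step 17
Reactants: 25 ladderane octanol
Product: 26 ladderane octyl methanesulfonate
Conditions: MsCl, Et3N, CH2Cl2, 0 °C
Reagents that add atoms: methanesulfonyl chloride, CS(Cl)(=O)=O
Why: Mesylation of a primary alcohol gives the electrophile for etherification.

Step 18
Reactants: 26 ladderane octyl methanesulfonate; 27 2,2-dimethyl-1,3-dioxan-5-ol
Product: 29 acetonide of the target, via sodium alkoxide 28 (not isolated)
Conditions: 27, NaH, DMF, 0 °C → rt; then 26, Bu4NI (cat.), 50 °C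
Reagents that add atoms: none
Why: Williamson ether synthesis by SN2 attack of the alkoxide of a symmetric secondary alcohol on a primary sulfonate; the glycerol carbon is not a stereocenter, and iodide catalysis favours substitution over elimination.

Step 19
Reactants: 29 acetonide of the target
Product: 30 2-{[8-(tetracyclo[6.4.0.0^2,7.0^3,6]dodecan-10-yl)octyl]oxy}propane-1,3-diol (target)
Conditions: AcOH/H2O (4:1), 40 °C
Reagents that add atoms: none
Why: Acid hydrolysis of the isopropylidene acetal frees the 1,3-diol; the dialkyl ether and the saturated ladder are inert to dilute aqueous acid at this temperature.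

## Compound list

1 | (S)-cyclohex-3-ene-1-carboxylic acid | OC(=O)[C@H]1CCC=CC1 | starting material
2 | (S)-cyclohex-3-en-1-ylmethanol | OC[C@H]1CCC=CC1 | intermediate
3 | (S)-cyclohex-3-en-1-ylmethyl 4-methylbenzenesulfonate | Cc1ccc(cc1)S(=O)(=O)OC[C@H]1CCC=CC1 | intermediate
4 | 7-bromoheptan-1-ol | OCCCCCCCBr | starting material
5 | (7-bromoheptyloxy)triisopropylsilane | CC(C)[Si](C(C)C)(C(C)C)OCCCCCCCBr | intermediate
6 | 7-(triisopropylsilyloxy)heptylmagnesium bromide | CC(C)[Si](C(C)C)(C(C)C)OCCCCCCC[Mg]Br | intermediate
7 | (S)-{[8-(cyclohex-3-en-1-yl)octyl]oxy}triisopropylsilane | CC(C)[Si](C(C)C)(C(C)C)OCCCCCCCC[C@H]1CCC=CC1 | intermediate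
8 | trichloroacetyl chloride | ClC(=O)C(Cl)(Cl)Cl | starting material
9 | dichloroketene | ClC(Cl)=C=O | intermediate
10 | cis-fused 8,8-dichlorobicyclo[4.2.0]octan-7-one with the 8-(triisopropylsilyloxy)octyl chain at C4 (drawn, H-1, H-4, H-6 cis) or C3; formed with the facial diastereomers | CC(C)[Si](C(C)C)(C(C)C)OCCCCCCCC[C@H]1CC[C@@H]2[C@H](C1)C(=O)C2(Cl)Cl | intermediate
11 | cis-fused bicyclo[4.2.0]octan-7-one with the chain at C4 (drawn) or C3; same isomer set | CC(C)[Si](C(C)C)(C(C)C)OCCCCCCCC[C@H]1CC[C@@H]2[C@H](C1)C(=O)C2 | intermediate
12 | p-toluenesulfonyl hydrazide | Cc1ccc(cc1)S(=O)(=O)NN | starting material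
13 | p-toluenesulfonylhydrazones of 11 | CC(C)[Si](C(C)C)(C(C)C)OCCCCCCCC[C@H]1CC[C@@H]2[C@H](C1)C(=NNS(=O)(=O)c3ccc(C)cc3)C2 | intermediate
14 | bicyclo[4.2.0]oct-7-en-7-yllithium with the chain on ring A (one regioisomer drawn) | CC(C)[Si](C(C)C)(C(C)C)OCCCCCCCC[C@H]1CC[C@@H]2[C@H](C1)C([Li])=C2 | intermediate
15 | triisopropyl{[8-(cis-bicyclo[4.2.0]oct-7-en-3-yl)octyl]oxy}silane, H-1, H-3, H-6 cis (chain on the cyclobutene face of ring A); the single diastereomer kept in step 8 | CC(C)[Si](C(C)C)(C(C)C)OCCCCCCCC[C@H]1CC[C@@H]2[C@H](C1)C=C2 | intermediate
16 | 4,4-dichlorotricyclo[4.4.0.0^2,5]decan-3-one with the chain at C9 (drawn) or C8; all fusions cis, rings A and C anti | CC(C)[Si](C(C)C)(C(C)C)OCCCCCCCC[C@H]1CC[C@@H]2[C@H](C1)[C@H]1C(=O)C(Cl)(Cl)[C@@H]21 | intermediate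
17 | tricyclo[4.4.0.0^2,5]decan-3-one with the chain at C9 (drawn) or C8 | CC(C)[Si](C(C)C)(C(C)C)OCCCCCCCC[C@H]1CC[C@@H]2[C@H](C1)[C@H]1C(=O)C[C@@H]21 | intermediate
18 | p-toluenesulfonylhydrazone of 17 | CC(C)[Si](C(C)C)(C(C)C)OCCCCCCCC[C@H]1CC[C@@H]2[C@H](C1)[C@H]1C(=NNS(=O)(=O)c3ccc(C)cc3)C[C@@H]21 | intermediate
19 | tricyclo[4.4.0.0^2,5]dec-3-en-3-yllithium with the chain on ring A (one regioisomer drawn) | CC(C)[Si](C(C)C)(C(C)C)OCCCCCCCC[C@H]1CC[C@@H]2[C@H](C1)[C@H]1C([Li])=C[C@@H]21 | intermediate
20 | triisopropyl{[8-(tricyclo[4.4.0.0^2,5]dec-3-en-8-yl)octyl]oxy}silane; fusions cis, rings A and C anti, chain cis to ring B | CC(C)[Si](C(C)C)(C(C)C)OCCCCCCCC[C@H]1CC[C@@H]2[C@H](C1)[C@H]1C=C[C@@H]21 | intermediate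
21 | 5,5-dichlorotetracyclo[6.4.0.0^2,7.0^3,6]dodecan-4-one with the chain at C11 (drawn) or C10; all fusions cis, consecutive rings anti | CC(C)[Si](C(C)C)(C(C)C)OCCCCCCCC[C@H]1CC[C@@H]2[C@H](C1)[C@H]1[C@@H]3C(=O)C(Cl)(Cl)[C@@H]3[C@@H]21 | intermediate
22 | tetracyclo[6.4.0.0^2,7.0^3,6]dodecan-4-one with the chain at C11 (drawn) or C10 | CC(C)[Si](C(C)C)(C(C)C)OCCCCCCCC[C@H]1CC[C@@H]2[C@H](C1)[C@H]1[C@@H]3C(=O)C[C@@H]3[C@@H]21 | intermediate
23 | hydrazone of 22 | CC(C)[Si](C(C)C)(C(C)C)OCCCCCCCC[C@H]1CC[C@@H]2[C@H](C1)[C@H]1[C@@H]3C(=NN)C[C@@H]3[C@@H]21 | intermediate
24 | triisopropyl{[8-(tetracyclo[6.4.0.0^2,7.0^3,6]dodecan-10-yl)octyl]oxy}silane; ring stereochemistry as in the target | CC(C)[Si](C(C)C)(C(C)C)OCCCCCCCC[C@H]1CC[C@@H]2[C@H](C1)[C@H]1[C@@H]3CC[C@@H]3[C@@H]21 | intermediate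
25 | 8-(tetracyclo[6.4.0.0^2,7.0^3,6]dodecan-10-yl)octan-1-ol | OCCCCCCCC[C@H]1CC[C@@H]2[C@H](C1)[C@H]1[C@@H]3CC[C@@H]3[C@@H]21 | intermediate
26 | 8-(tetracyclo[6.4.0.0^2,7.0^3,6]dodecan-10-yl)octyl methanesulfonate | CS(=O)(=O)OCCCCCCCC[C@H]1CC[C@@H]2[C@H](C1)[C@H]1[C@@H]3CC[C@@H]3[C@@H]21 | intermediate
27 | 2,2-dimethyl-1,3-dioxan-5-ol | CC1(C)OCC(O)CO1 | starting material
28 | sodium 2,2-dimethyl-1,3-dioxan-5-olate | CC1(C)OCC([O-])CO1.[Na+] | intermediate
29 | 2,2-dimethyl-5-{[8-(tetracyclo[6.4.0.0^2,7.0^3,6]dodecan-10-yl)octyl]oxy}-1,3-dioxane | CC1(C)OCC(CO1)OCCCCCCCC[C@H]1CC[C@@H]2[C@H](C1)[C@H]1[C@@H]3CC[C@@H]3[C@@H]21 | intermediate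
30 | 2-{[8-(tetracyclo[6.4.0.0^2,7.0^3,6]dodecan-10-yl)octyl]oxy}propane-1,3-diol; all ring fusions cis, A/C and B/D anti, H-1, H-8, H-10 cis | OCC(CO)OCCCCCCCC[C@H]1CC[C@@H]2[C@H](C1)[C@H]1[C@@H]3CC[C@@H]3[C@@H]21 | target

## Step count and least certain steps

Total: 19 steps. Longest linear sequence: 18 steps (1 → 30 through steps 1, 2 and 4–19; step 3 is a side branch).

**Step 13 (key step).** The strained cyclobutene of 20 may be consumed by ZnCl2-induced cationic ring opening or oligomerisation, or the ketene may oligomerise faster than it adds to a hindered alkene. Fallback, from 20: N,N-dimethylketeniminium triflate F1, made in the flask from N,N-dimethylacetamide, Tf2O and 2,4,6-collidine in CH2Cl2, should add to the same convex face to give the cyclobutaniminium triflate F2 (either regioisomer). Aqueous NaHCO3 hydrolysis then gives ketone 22, so the route is rejoined at 22 and step 14 falls away. No zinc salts are present, and the 2,4,6-collidine buffers the triflic acid that forms with F1.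

**Step 12.** With the second α-deprotonation slowed by the strain of the developing bicyclo[2.2.0]hexene, the monoanion may lose sulfinate first and enter diazo/carbene chemistry (ring contraction, fragmentation of the four-membered ring). Fallback, from 17: kinetic enolisation toward the CH2 group with KN(SiMe3)2 in THF at −78 °C and trapping with PhNTf2 gives the cyclobutenyl triflate F3. Reduction with Pd(OAc)2/PPh3, HCO2H and Bu3N in DMF at 40 °C replaces the triflate by hydrogen and returns to 20.

**Step 8 (with step 5).** Step 5 is expected to show poor facial selectivity, and the chromatographic resolution of the two facial diastereomers may fail because they differ only in a remote relationship within an apolar molecule. Fallback, from 2, which moves the separation to small, polar compounds: silylation (TIPSCl, imidazole) gives the silyl ether F4; addition of 9 gives the dichlorocyclobutanones F5, Zn/AcOH gives the ketones F6, and condensation with 12 gives the tosylhydrazones F7; n-BuLi converts these through the cyclobutenyllithium F8 into the bicyclic alkene silyl ethers F9 (both facial diastereomers); TBAF frees the primary alcohols, and the cis alcohol F10 is separated from its trans diastereomer F11 on silica, where the hydroxyl group sits next to the stereocenter on a small rigid skeleton; tosylation gives the tosylate F12, and Li2CuCl4-catalysed coupling with Grignard reagent 6 returns to 15.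

**Step 15.** Hydrazone formation may stall at the azine, or the strained ketone may undergo base-induced C–C cleavage before it is fully converted; partial loss of the silyl group would be harmless, since step 16 removes it. Fallback, from 22: condensation with 12 gives the tosylhydrazone F13, which is reduced with catecholborane in CHCl3 at 0 °C and decomposed with NaOAc·3H2O at up to 50 °C (catecholborane variant of the Caglioti reduction), returning to 24.

**Step 18.** E2 elimination of mesylate 26 by the hindered secondary alkoxide may compete with substitution. Fallback, from 25: Rh2(OAc)4-catalysed O–H insertion of dimethyl diazomalonate in CH2Cl2 at rt gives the dimethyl 2-alkoxymalonate F14. LiAlH4 in THF at 0 °C reduces both esters and gives 30 directly, bypassing 26 and 29.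

## Further compounds

F1 | step 13 | N,N-dimethylketeniminium trifluoromethanesulfonate | C=C=[N+](C)C.[O-]S(=O)(=O)C(F)(F)F
F2 | step 13 | N,N-dimethyliminium triflate corresponding to ketone 22 (one regioisomer drawn) | CC(C)[Si](C(C)C)(C(C)C)OCCCCCCCC[C@H]1CC[C@@H]2[C@H](C1)[C@H]1[C@@H]3C(=[N+](C)C)C[C@@H]3[C@@H]21.[O-]S(=O)(=O)C(F)(F)F
F3 | step 12 | tricyclo[4.4.0.0^2,5]dec-3-en-3-yl trifluoromethanesulfonate with the silyloxyoctyl chain (one regioisomer drawn) | CC(C)[Si](C(C)C)(C(C)C)OCCCCCCCC[C@H]1CC[C@@H]2[C@H](C1)[C@H]1C(OS(=O)(=O)C(F)(F)F)=C[C@@H]21
F4 | step 8 | (S)-(cyclohex-3-en-1-ylmethoxy)triisopropylsilane | CC(C)[Si](C(C)C)(C(C)C)OC[C@H]1CCC=CC1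
F5 | step 8 | cis-fused 8,8-dichlorobicyclo[4.2.0]octan-7-ones with the silyloxymethyl group on ring A (cis-face 4-substituted isomer drawn) | CC(C)[Si](C(C)C)(C(C)C)OC[C@H]1CC[C@@H]2[C@H](C1)C(=O)C2(Cl)Cl
F6 | step 8 | corresponding bicyclo[4.2.0]octan-7-ones | CC(C)[Si](C(C)C)(C(C)C)OC[C@H]1CC[C@@H]2[C@H](C1)C(=O)C2
F7 | step 8 | p-toluenesulfonylhydrazones of F6 | CC(C)[Si](C(C)C)(C(C)C)OC[C@H]1CC[C@@H]2[C@H](C1)C(=NNS(=O)(=O)c3ccc(C)cc3)C2
F8 | step 8 | bicyclo[4.2.0]oct-7-en-7-yllithium with the silyloxymethyl group (one regioisomer drawn) | CC(C)[Si](C(C)C)(C(C)C)OC[C@H]1CC[C@@H]2[C@H](C1)C([Li])=C2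
F9 | step 8 | (bicyclo[4.2.0]oct-7-en-3-ylmethoxy)triisopropylsilane (cis isomer drawn; formed with the trans isomer) | CC(C)[Si](C(C)C)(C(C)C)OC[C@H]1CC[C@@H]2[C@H](C1)C=C2
F10 | step 8 | cis-bicyclo[4.2.0]oct-7-en-3-ylmethanol, H-1, H-3, H-6 cis | OC[C@H]1CC[C@@H]2[C@H](C1)C=C2
F11 | step 8 | diastereomer of F10 with H-3 trans to H-1 and H-6 | OC[C@H]1CC[C@H]2[C@@H](C1)C=C2
F12 | step 8 | 4-methylbenzenesulfonate of F10 | Cc1ccc(cc1)S(=O)(=O)OC[C@H]1CC[C@@H]2[C@H](C1)C=C2
F13 | step 15 | p-toluenesulfonylhydrazone of 22 (one regioisomer drawn) | CC(C)[Si](C(C)C)(C(C)C)OCCCCCCCC[C@H]1CC[C@@H]2[C@H](C1)[C@H]1[C@@H]3C(=NNS(=O)(=O)c4ccc(C)cc4)C[C@@H]3[C@@H]21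
F14 | step 18 | dimethyl 2-{[8-(tetracyclo[6.4.0.0^2,7.0^3,6]dodecan-10-yl)octyl]oxy}malonate | COC(=O)C(OCCCCCCCC[C@H]1CC[C@@H]2[C@H](C1)[C@H]1[C@@H]3CC[C@@H]3[C@@H]21)C(=O)OC
A1 | alternative 1 | cis-bicyclo[6.4.0]dodeca-2,4,6,10-tetraene (meso) | C1=CC[C@H]2C=CC=CC=C[C@H]2C1
A2 | alternative 1 | tricyclic cyclohexadiene valence isomer of A1 (ring A cyclohexene, ring B, cyclohexadiene; anti isomer) | C1=CC[C@@H]2[C@H](C1)[C@H]1C=CC=C[C@@H]21
A3 | alternative 1 | meso tetracyclo[6.4.0.0^2,7.0^3,6]dodeca-4,10-diene | C1=CC[C@@H]2[C@H](C1)[C@H]1[C@@H]3C=C[C@@H]3[C@@H]21
A4 | alternative 2 | (3E,9E)-6-[8-(2,2-dimethyl-1,3-dioxan-5-yloxy)octyl]dodeca-1,3,9,11-tetraene, C6 configured as C10 of the target | CC1(C)OCC(CO1)OCCCCCCCC[C@@H](CC/C=C/C=C)C/C=C/C=C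
A5 | alternative 2 | acetonide of the target (identical with 29) | CC1(C)OCC(CO1)OCCCCCCCC[C@H]1CC[C@@H]2[C@H](C1)[C@H]1[C@@H]3CC[C@@H]3[C@@H]21
A6 | alternative 3 | housane carbaldehyde p-toluenesulfonylhydrazone (cyclopropane fused to ring C anti to ring B, acetonide chain) | CC1(C)OCC(CO1)OCCCCCCCC[C@H]1CC[C@@H]2[C@H](C1)[C@H]1[C@@H]3C(C=NNS(=O)(=O)c4ccc(C)cc4)[C@@H]3[C@@H]21
A7 | alternative 3 | tetracyclic ladderene with ring D cyclobutene and acetonide chain | CC1(C)OCC(CO1)OCCCCCCCC[C@H]1CC[C@@H]2[C@H](C1)[C@H]1[C@@H]3C=C[C@@H]3[C@@H]21
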